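**Plan**
- Retrosynthesis: the two aryl–CH bonds at the bridging carbon are cut first (two identical chroman ketones plus 6-methylheptanal), then the O–C(CH3)2 bond of each dihydropyran ring (back to an o-prenylphenol), then the O-benzyl helper, the aryl–CH2 bond of the prenyl group and the aryl–C(=O) bond, ending at phloroglucinol.
- Forward: phloroglucinol is acylated, C-prenylated and benzylated on the hydroxyl para to the ketone; one acid-mediated operation then closes the dihydropyran ring (O–C bond) of each monomer and joins two of the resulting chromans through the aldehyde carbon; hydrogenolysis removes the two benzyl helpers.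
- Enabling feature: in each phloroglucinol ring the side chain ArCH2–CH=C(CH3)2 sits ortho to a phenol oxygen, so protonation gives a tertiary cation placed for six-membered O–C closure; with the para oxygen benzylated, only the oxygen ortho to the isobutyryl C=O can close, and the one remaining ring CH (later C-6) is the only carbon that can be bridged.
- Stereochemistry: none has to be set; the bridging carbon bears two identical aryl groups and C-2 of each chroman is gem-dimethyl.

Key step: step 4

Remark: 6-methylheptanal is taken as a purchasable flavour-grade aldehyde.

**Step 1**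
Reactants: 1 phloroglucinol (benzene-1,3,5-triol); 2 isobutyryl chloride (2-methylpropanoyl chloride)
Product: 3 phlorisobutyrophenone (2-methyl-1-(2,4,6-trihydroxyphenyl)propan-1-one)
Conditions: AlCl3 (3.5 equiv), PhNO2, rt to 65 °C; aq HCl work-up
Reagents that add atoms: none
Why: Friedel–Crafts acylation of the very electron-rich triol; the chelated acyl group deactivates the ring, so mono-acylation should prevail.

**Step 2**
Reactants: 3 phlorisobutyrophenone; 4 prenyl bromide (1-bromo-3-methylbut-2-ene)
Product: 5 2-methyl-1-[2,4,6-trihydroxy-3-(3-methylbut-2-en-1-yl)phenyl]propan-1-one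
Conditions: 4 (0.9 equiv), KOH (1.1 equiv), H2O, 0 °C to rt; then acidify
Reagents that add atoms: none
Why: C-alkylation of the ambident phloroglucinolate (a vinylogous β-triketone enolate) by the soft allylic bromide, favoured over O-alkylation in water; a slight deficit of 4 should limit double prenylation, and the two free ring carbons of 3 are equivalent.

**Step 3**
Reactants: 5 2-methyl-1-[2,4,6-trihydroxy-3-(3-methylbut-2-en-1-yl)phenyl]propan-1-one
Product: 6 1-[4-(benzyloxy)-2,6-dihydroxy-3-(3-methylbut-2-en-1-yl)phenyl]-2-methylpropan-1-one
Conditions: BnBr (1.0 equiv), K2CO3 (1.1 equiv), acetone, rt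
Reagents that add atoms: benzyl bromide, BrCc1ccccc1
Why: Williamson etherification: the hydroxyl para to the ketone is the most acidic (vinylogous acid) and cannot be held in a hydrogen bond to the C=O, so one equivalent of weak base and bromide should etherify it first, and K2CO3 in acetone favours O- over C-benzylation.

**Step 4**
Reactants: 6 1-[4-(benzyloxy)-2,6-dihydroxy-3-(3-methylbut-2-en-1-yl)phenyl]-2-methylpropan-1-one (2 equiv); 7 6-methylheptanal
Product: 9 1,1'-[(6-methylheptane-1,1-diyl)bis(5-benzyloxy-7-hydroxy-2,2-dimethyl-3,4-dihydro-2H-chromene-6,8-diyl)]bis(2-methylpropan-1-one) (bridge at C-6 and ketone at C-8 of each chroman), via benzyloxy chroman ketone 8 (not isolated)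
Conditions: TsOH·H2O (20 mol%), ClCH2CH2Cl, 60 °C until the alkene is consumed; then 7 (0.5 equiv), 60 °C
Reagents that add atoms: none
Why: TsOH protonates the trisubstituted alkene of 6 at its CH terminus to give the tertiary carbocation, which is captured by the only free phenol oxygen next to the side chain (the hydroxyl ortho to the isobutyryl group), forming the O–C(CH3)2 bond and chroman 8; the same acid then activates aldehyde 7 for Friedel–Crafts hydroxyalkylation by the one free aromatic CH of 8 (C-6), the carbinol ionises to an o-quinone methide/benzylic cation stabilised by the 7-hydroxyl and the para ring oxygen, and a second molecule of 8 adds to give 9. The closest known reaction types are the acid-catalysed cycloisomerisation of o-prenylphenols to 2,2-dimethylchromans (intramolecular Markovnikov hydroalkoxylation) and the acid-catalysed phenol–aldehyde condensation to alkylidene-bisphenols that underlies methylene-bridged acylphloroglucinol dimers and resorcinarenes. Each dihydropyran ring closes in the 6-endo-trig mode through the tertiary cation; the 5-exo alternative would need a secondary cation and is not expected. No stereocentre is created, since C-2 of each chroman carries two methyl groups and the bridging carbon carries two identical aryl groups. The step needs regiocontrol over which oxygen closes the ring and which carbon is bridged: the benzyl ether on the oxygen para to the ketone leaves a single flanking hydroxyl and also blocks acid-induced reopening and reclosure onto the other oxygen, while 8 has a single nucleophilic carbon. Adding 7 only after the alkene has been consumed should remove Prins and o-quinone methide–alkene side reactions, and any reopening of the chroman is degenerate.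

**Step 5**
Reactants: 9 the bis-chroman dibenzyl ether
Product: 10 1,1'-[(6-methylheptane-1,1-diyl)bis(5,7-dihydroxy-2,2-dimethyl-3,4-dihydro-2H-chromene-6,8-diyl)]bis(2-methylpropan-1-one) (target)
Conditions: H2 (1 atm), 10% Pd/C, EtOAc, rt
Reagents that add atoms: none
Why: Hydrogenolysis of the two aryl benzyl ethers over Pd/C under neutral conditions; the tertiary alkyl aryl ether of the chroman, the chelated hindered ketones and the diarylmethine should not be touched, and no acid is present that could reopen the dihydropyran rings.

**Compound list**
1 | phloroglucinol (benzene-1,3,5-triol) | Oc1cc(O)cc(O)c1 | starting material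
2 | isobutyryl chloride (2-methylpropanoyl chloride) | CC(C)C(Cl)=O | starting material
3 | phlorisobutyrophenone (2-methyl-1-(2,4,6-trihydroxyphenyl)propan-1-one) | CC(C)C(=O)c1c(O)cc(O)cc1O | intermediate
4 | prenyl bromide (1-bromo-3-methylbut-2-ene) | CC(C)=CCBr | starting material
5 | 2-methyl-1-[2,4,6-trihydroxy-3-(3-methylbut-2-en-1-yl)phenyl]propan-1-one | CC(C)C(=O)c1c(O)cc(O)c(CC=C(C)C)c1O | intermediate
6 | 1-[4-(benzyloxy)-2,6-dihydroxy-3-(3-methylbut-2-en-1-yl)phenyl]-2-methylpropan-1-one | CC(C)C(=O)c1c(O)cc(OCc2ccccc2)c(CC=C(C)C)c1O | intermediate
7 | 6-methylheptanal | CC(C)CCCCC=O | starting material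
8 | 1-[5-(benzyloxy)-7-hydroxy-2,2-dimethyl-3,4-dihydro-2H-chromen-8-yl]-2-methylpropan-1-one | CC(C)C(=O)c1c(O)cc(OCc3ccccc3)c2c1OC(C)(C)CC2 | intermediate
9 | 1,1'-[(6-methylheptane-1,1-diyl)bis(5-benzyloxy-7-hydroxy-2,2-dimethyl-3,4-dihydro-2H-chromene-6,8-diyl)]bis(2-methylpropan-1-one) | CC(C)CCCCC(c1c(OCc3ccccc3)c2c(c(C(=O)C(C)C)c1O)OC(C)(C)CC2)c1c(OCc3ccccc3)c2c(c(C(=O)C(C)C)c1O)OC(C)(C)CC2 | intermediate
10 | 1,1'-[(6-methylheptane-1,1-diyl)bis(5,7-dihydroxy-2,2-dimethyl-3,4-dihydro-2H-chromene-6,8-diyl)]bis(2-methylpropan-1-one) | CC(C)CCCCC(c1c(O)c2c(c(C(=O)C(C)C)c1O)OC(C)(C)CC2)c1c(O)c2c(c(C(=O)C(C)C)c1O)OC(C)(C)CC2 | target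

**Totals**
Total steps: 5. Longest linear sequence: 5 steps (1 → 3 → 5 → 6 → 9 → 10).

**Steps most likely to fail**

Step 4. The second C-arylation at the crowded carbon between the benzyloxy and hydroxyl groups may be slow, so that the benzylic cation eliminates and oligomerises; prolonged acid contact may also cause loss or O-to-C migration of a benzyl group. The fallback separates ring closure from dimerisation and dimerises the free phenol without strong acid. It sets out from 6, which is cyclised with TsOH·H2O alone in ClCH2CH2Cl and isolated as 8. Hydrogenolysis (H2, 10% Pd/C, EtOAc) should give 1-(5,7-dihydroxy-2,2-dimethyl-3,4-dihydro-2H-chromen-8-yl)-2-methylpropan-1-one F1. Two equivalents of F1 are then condensed with 7 under secondary-amine catalysis (pyrrolidine, cat., MeOH, rt to 40 °C): Knoevenagel condensation to the o-quinone methide and Michael addition of the second F1, the biomimetic mode of dimerisation. This comes back to the route at 10.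

Step 3. Site selectivity of the mono-etherification may be eroded, since the para hydroxyl is flanked by the prenyl group: etherification of a hydroxyl ortho to the ketone, double benzylation or C-benzylation at the free ring carbon may compete. The fallback changes the order of events. It sets out from 3, whose unhindered para hydroxyl is benzylated (benzyl bromide, K2CO3, acetone) to 1-[4-(benzyloxy)-2,6-dihydroxyphenyl]-2-methylpropan-1-one F2. C-prenylation of F2 with 4 (KOH, H2O, 0 °C), for which the two free ring carbons are equivalent, should give 6, where the route is rejoined.

Step 2. Over-alkylation of the polyanion (second C-prenylation, geminal dialkylation with dearomatisation, O-prenylation) may consume the material. The fallback uses electrophilic instead of anionic prenylation. It sets out from 3, which is treated with 2-methylbut-3-en-2-ol and BF3·OEt2 (cat.) in dioxane at rt: a Friedel–Crafts alkylation of the neutral phenol by the prenyl cation, run to partial conversion so that no polyanion is involved. It comes back to the route at 5 and makes no new compound (F0).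

**Further compounds**
F1 | step 4 | 1-(5,7-dihydroxy-2,2-dimethyl-3,4-dihydro-2H-chromen-8-yl)-2-methylpropan-1-one | CC(C)C(=O)c1c(O)cc(O)c2c1OC(C)(C)CC2
F2 | step 3 | 1-[4-(benzyloxy)-2,6-dihydroxyphenyl]-2-methylpropan-1-one | CC(C)C(=O)c1c(O)cc(OCc2ccccc2)cc1O
F0 | step 2 | none | none
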